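**Strategy.** Ring B is a cyclohexenone whose C5–C6 edge is a two-carbon unit carrying the carbonyl carbon and whose C7–C8–C9–C10 edge is a four-carbon unit; ring A (C1–C4) links C10 to C5. The route rests on an intramolecular Diels–Alder reaction of an acyclic nitro triene. An (E)-nitroalkene (C5=C6, nitro standing in for the C6 ketone) adds to a 2,3,4-trisubstituted diene (C7=C8–C9=C10). This forms C6–C7 and C5–C10, both rings and the C5 and C10 stereocentres at once, steered by the C3 acetoxy centre taken from (S)-pantolactone. A Nef reaction and migration of the double bond into conjugation then give the enone.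

Key step: step 9

Remark: drimane numbering is used (ring A = C1–C5 and C10, ring B = C5–C10, C11 = oxymethylene on C9). In this numbering the target is 3R,5S,9R,10S: H-3, H-5 and H-9 lie on one face, and the 3-acetoxy group, the C10 methyl and C11 on the other.

**Step 1**
Reactants: 1 but-2-yn-1-ol; 2 isopropenylmagnesium bromide
Product: 4 (2Z)-3-iodo-2-(prop-1-en-2-yl)but-2-en-1-ol, via cyclic alkenylmagnesium alkoxide 3 (not isolated)
Conditions: 2 (4 equiv), CuI (10 mol %), THF–toluene, reflux; then I2, −78 to 0 °C; aq. NH4Cl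
Reagents that add atoms: iodine, II
Why: Chelation-controlled anti-carbomagnesiation of the propargylic alkoxide puts isopropenyl on the carbinol-proximal carbon and magnesium on the distal carbon of a five-membered chelate, and iodinolysis with retention should give the Z iodide (iodine cis to CH2OH).

**Step 2**
Reactants: 4 (2Z)-3-iodo-2-(prop-1-en-2-yl)but-2-en-1-ol; 5 umbelliferone
Product: 6 7-{[(2Z)-3-iodo-2-(prop-1-en-2-yl)but-2-en-1-yl]oxy}-2H-chromen-2-one
Conditions: PPh3, DIAD, THF, 0 °C to rt
Reagents that add atoms: none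
Why: Mitsunobu etherification of an unhindered primary allylic alcohol with an acidic phenol should proceed by SN2 substitution without touching the vinyl iodide.

**Step 3**
Reactants: 7 (S)-(+)-pantolactone
Product: 8 (3S)-4,4-dimethyloxolane-2,3-diol (lactol, anomeric mixture)
Conditions: i-Bu2AlH (2.2 equiv), CH2Cl2, −78 °C; Rochelle salt
Reagents that add atoms: none
Why: Half-reduction of the lactone by i-Bu2AlH stops at the aluminium lactolate at low temperature, and the carbinol stereocentre is not involved.

**Step 4**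
Reactants: 8 (3S)-4,4-dimethyloxolane-2,3-diol
Product: 9 (3R)-2,2-dimethylpent-4-ene-1,3-diol
Conditions: Ph3PCH3Br, KOtBu (3.5 equiv each), THF, 0 °C to reflux
Reagents that add atoms: methyltriphenylphosphonium bromide, C[P+](c1ccccc1)(c1ccccc1)c1ccccc1.[Br-]
Why: Wittig methylenation of the open hydroxy-aldehyde form of the lactol should give the vinyl carbinol, the adjacent alkoxide suppressing enolisation so that the stereocentre is kept.

**Step 5**
Reactants: 9 (3R)-2,2-dimethylpent-4-ene-1,3-diol; 6 7-{[(2Z)-3-iodo-2-(prop-1-en-2-yl)but-2-en-1-yl]oxy}-2H-chromen-2-one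
Product: 11 7-{[(2Z,6R)-6,8-dihydroxy-3,7,7-trimethyl-2-(prop-1-en-2-yl)oct-2-en-1-yl]oxy}-2H-chromen-2-one, via B-alkyl-9-BBN borane 10 (not isolated)
Conditions: 9-BBN (3.3 equiv), THF, rt; then H2O, 6, Pd(dppf)Cl2 (5 mol %), AsPh3, Cs2CO3, DMF–THF–H2O, rt
Reagents that add atoms: 9-BBN, [H]B1C2CCCC1CCC2 (its atoms stay only in intermediate 10)
Why: Anti-Markovnikov hydroboration of the monosubstituted alkene followed by B-alkyl Suzuki–Miyaura coupling with retention at the vinyl iodide should give the tetrasubstituted Z alkene with the new chain cis to the aryloxymethyl group.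

**Step 6**
Reactants: 11 diol
Product: 12 (3R,6Z)-3-hydroxy-2,2,6-trimethyl-8-[(2-oxo-2H-chromen-7-yl)oxy]-7-(prop-1-en-2-yl)oct-6-enal
Conditions: TEMPO (10 mol %), PhI(OAc)2, CH2Cl2, rt
Reagents that add atoms: none
Why: The oxoammonium oxidation (TEMPO/PhI(OAc)2) is selective for the primary over the hindered secondary alcohol, and the aldehyde has no α-hydrogen and cannot epimerise or dehydrate.

**Step 7**
Reactants: 12 hydroxy aldehyde; 13 nitromethane
Product: 14 7-{[(2Z,6R)-6,8-dihydroxy-3,7,7-trimethyl-9-nitro-2-(prop-1-en-2-yl)non-2-en-1-yl]oxy}-2H-chromen-2-one (both C8 epimers)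
Conditions: 13 (10 equiv), tetramethylguanidine (10 mol %), THF, 0 °C
Reagents that add atoms: none
Why: The Henry (nitroaldol) addition to a non-enolisable aldehyde should be clean under mild amidine-type base, and the new carbinol configuration is irrelevant because it is eliminated next.

**Step 8**
Reactants: 14 nitro diol
Product: 16 (1E,4R,7Z)-3,3,7-trimethyl-1-nitro-9-[(2-oxo-2H-chromen-7-yl)oxy]-8-(prop-1-en-2-yl)nona-1,7-dien-4-yl acetate, via β-nitro diacetate 15 (not isolated)
Conditions: Ac2O, Et3N, DMAP (cat.), CH2Cl2, 0 °C to rt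
Reagents that add atoms: acetic anhydride, CC(=O)OC(C)=O
Why: Double acetylation followed by E1cB loss of acetate from the β-nitro acetate should install the C3 acetate and the (E)-nitroalkene in one operation.

**Step 9**
Reactants: 16 nitro triene
Product: 17 (3R,5S,6R,10R)-3-acetoxy-6-nitro-11-[(2-oxo-2H-chromen-7-yl)oxy]drim-8-ene (trans-fused; H-5 anti to the C10 methyl, nitro syn to H-5, acetoxy syn to the C10 methyl)
Conditions: toluene (0.01 M), BHT (cat.), 110 °C, sealed tube
Reagents that add atoms: none
Why: A concerted, asynchronous normal-demand [4+2] cycloaddition joins the (E)-nitroalkene C5=C6 to the s-cis diene C7=C8–C9=C10, the C6–C7 bond to the unhindered CH2 terminus leading and the congested C5–C10 bond following; the closest known type is the thermal intramolecular Diels–Alder reaction of (E)-1-nitrodeca-1,7,9-trienes. Ring B is closed by the cycloaddition itself (both new bonds suprafacial on each partner) and ring A is closed as the six-membered tether ring through the C5–C10 bond (fused mode, tether on the diene terminus). The nitro-endo transition state, with the tether on the outside position of the Z C9=C10 alkene, should set H-5 anti to the C10 methyl (trans-decalin) and the nitro group syn to H-5. The absolute sense at C5 and C10 is controlled by the C3 stereocentre, whose acetoxy group takes the equatorial site of the chair-like tether and so ends syn to the angular methyl. The step needs π-facial and endo selectivity; a cis-fused isomer with the same C3/C10 relationship converges later because C5 becomes epimerisable next to the C6 ketone, and any nitronate formed by the nitroalkene acting as heterodiene should relay to the same product by [3,3] shift. The gem-dimethyl group at C4 and the high dienophilicity of the nitroalkene offset the hindrance, and 110 °C lies well below [1,5]-hydrogen shift of the diene or Claisen rearrangement of the aryl allyl ether.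

**Step 10**
Reactants: 17 nitro octalin
Product: 19 (3R,5S,10R)-3-acetoxy-11-[(2-oxo-2H-chromen-7-yl)oxy]drim-8-en-6-one, via DBU-H nitronate 18 (not isolated)
Conditions: DBU, THF, 0 °C; then aq. TiCl3, NH4OAc, rt
Reagents that add atoms: water, O
Why: The reductive Nef reaction (McMurry) reduces the nitronate with trivalent titanium to the imine, which hydrolyses at pH 5–6 to the ketone without harming the acetate, the coumarin or the allylic aryl ether.

**Step 11**
Reactants: 19 β,γ-unsaturated ketone
Product: 20 target, (3R,5S,9R,10S)-3-acetoxy-11-[(2-oxo-2H-chromen-7-yl)oxy]drim-7-en-6-one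
Conditions: TsOH·H2O (10 mol %), CH2Cl2, 0 °C to rt
Reagents that add atoms: none
Why: Acid-catalysed enolisation towards C7 gives the conjugated dienol, and kinetic protonation at C9 from the face opposite the axial C10 methyl should move the double bond to C7=C8 with H-9 syn to H-5; C5 can equilibrate to the trans ring fusion, and acid avoids the vinylogous loss of aryloxide that base would cause.

**Compound list**
1 | but-2-yn-1-ol | CC#CCO | starting material
2 | isopropenylmagnesium bromide | C=C(C)[Mg]Br | starting material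
3 | 3-methyl-4-(prop-1-en-2-yl)-2,5-dihydro-1,2-oxamagnesole (cyclic alkenylmagnesium alkoxide) | CC1=C(C(C)=C)CO[Mg]1 | intermediate
4 | (2Z)-3-iodo-2-(prop-1-en-2-yl)but-2-en-1-ol | OC/C(C(C)=C)=C(/C)I | intermediate
5 | umbelliferone (7-hydroxy-2H-chromen-2-one) | Oc1ccc2ccc(=O)oc2c1 | starting material
6 | 7-{[(2Z)-3-iodo-2-(prop-1-en-2-yl)but-2-en-1-yl]oxy}-2H-chromen-2-one | O=c1ccc2ccc(OC/C(C(C)=C)=C(/C)I)cc2o1 | intermediate
7 | (S)-(+)-pantolactone, (3S)-3-hydroxy-4,4-dimethyloxolan-2-one | CC1(C)COC(=O)[C@H]1O | starting material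
8 | (3S)-4,4-dimethyloxolane-2,3-diol (anomeric mixture) | CC1(C)COC(O)[C@H]1O | intermediate
9 | (3R)-2,2-dimethylpent-4-ene-1,3-diol | C=C[C@@H](O)C(C)(C)CO | intermediate
10 | B-alkyl-9-BBN adduct of 9, both hydroxyls as O-(9-BBN) borinates | C(C[C@@H](OB1C2CCCC1CCC2)C(C)(C)COB1C2CCCC1CCC2)B1C2CCCC1CCC2 | intermediate
11 | 7-{[(2Z,6R)-6,8-dihydroxy-3,7,7-trimethyl-2-(prop-1-en-2-yl)oct-2-en-1-yl]oxy}-2H-chromen-2-one | O=c1ccc2ccc(OC/C(C(C)=C)=C(/C)CC[C@@H](O)C(C)(C)CO)cc2o1 | intermediate
12 | (3R,6Z)-3-hydroxy-2,2,6-trimethyl-8-[(2-oxo-2H-chromen-7-yl)oxy]-7-(prop-1-en-2-yl)oct-6-enal | O=c1ccc2ccc(OC/C(C(C)=C)=C(/C)CC[C@@H](O)C(C)(C)C=O)cc2o1 | intermediate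
13 | nitromethane | C[N+](=O)[O-] | starting material
14 | 7-{[(2Z,6R)-6,8-dihydroxy-3,7,7-trimethyl-9-nitro-2-(prop-1-en-2-yl)non-2-en-1-yl]oxy}-2H-chromen-2-one (C8 epimers) | O=c1ccc2ccc(OC/C(C(C)=C)=C(/C)CC[C@@H](O)C(C)(C)C(O)C[N+](=O)[O-])cc2o1 | intermediate
15 | diacetate of 14 (β-nitro acetate) | O=c1ccc2ccc(OC/C(C(C)=C)=C(/C)CC[C@@H](OC(C)=O)C(C)(C)C(OC(C)=O)C[N+](=O)[O-])cc2o1 | intermediate
16 | (1E,4R,7Z)-3,3,7-trimethyl-1-nitro-9-[(2-oxo-2H-chromen-7-yl)oxy]-8-(prop-1-en-2-yl)nona-1,7-dien-4-yl acetate | O=c1ccc2ccc(OC/C(C(C)=C)=C(/C)CC[C@@H](OC(C)=O)C(C)(C)/C=C/[N+](=O)[O-])cc2o1 | intermediate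
17 | (3R,5S,6R,10R)-3-acetoxy-6-nitro-11-[(2-oxo-2H-chromen-7-yl)oxy]drim-8-ene | CC(=O)O[C@@H]1CC[C@@]2(C)C(COc3ccc4ccc(=O)oc4c3)=C(C)C[C@@H]([N+](=O)[O-])[C@@H]2C1(C)C | intermediate
18 | DBU-H salt of the C6 nitronate of 17 | CC(=O)O[C@@H]1CC[C@@]2(C)C(COc3ccc4ccc(=O)oc4c3)=C(C)CC(=[N+]([O-])[O-])[C@@H]2C1(C)C.C1CCC2=[NH+]CCCN2CC1 | intermediate
19 | (3R,5S,10R)-3-acetoxy-11-[(2-oxo-2H-chromen-7-yl)oxy]drim-8-en-6-one | CC(=O)O[C@@H]1CC[C@@]2(C)C(COc3ccc4ccc(=O)oc4c3)=C(C)CC(=O)[C@@H]2C1(C)C | intermediate
20 | (3R,5S,9R,10S)-3-acetoxy-11-[(2-oxo-2H-chromen-7-yl)oxy]drim-7-en-6-one | CC(=O)O[C@@H]1CC[C@@]2(C)[C@H](COc3ccc4ccc(=O)oc4c3)C(C)=CC(=O)[C@@H]2C1(C)C | target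

**Step count and risks**
Total steps: 11. Longest linear sequence: 9 steps (7 → 20 through steps 3–11; the branch from 1 through steps 1, 2 and 5–11 is equally long).

Steps most likely to fail:

1. Step 9 (key cycloaddition). The process at risk is weak π-facial discrimination by the C3 acetoxy group, or slow closure of the hindered C5–C10 bond so that polymerisation of the nitroalkene competes. Fallback: setting out from 16, SnCl4 in CH2Cl2 at −78 °C should make the nitroalkene react as a heterodiene with the C9=C10 double bond (inverse-demand hetero-Diels–Alder reaction). This gives the bicyclic nitronate F1, in which ring A and the C5–C10 bond are already in place. Warming F1 in toluene should then induce the [3,3]-sigmatropic shift of the allylic nitronate (O–C9 broken, C6–C7 made), which comes back to the route at 17.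

2. Step 11 (olefin migration). The process at risk is protonation of the dienol at C9 from both faces, or vinylogous loss of the aryloxide from C11. Fallback: setting out from 19, DBU in CH2Cl2 deliberately expels umbelliferone by 1,6-elimination to give the dienone F2. Excess 9-BBN should then reduce the ketone in 1,2 fashion and hydroborate the exocyclic C9=C11 methylene from the face opposite the angular methyl; NaBO3·4H2O oxidation gives the diol F3 with H-9 syn to H-5 (C6 configuration of no consequence). MnO2 should oxidise only the allylic C6 carbinol to the hydroxy enone F4, and Mitsunobu etherification of F4 with 5 (PPh3, DIAD) comes back to the route at 20.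

3. Step 5 (B-alkyl Suzuki–Miyaura coupling). The process at risk is slow oxidative addition and transmetalation at the tetrasubstituted iodide, during which zerovalent palladium ionises the allylic aryl ether or aqueous base opens the lactone. Fallback: setting out from 4 and the borane 10, the same coupling is run on the free alcohol, which has no aryl ether, to give the triol F5. A Mitsunobu reaction of F5 with 5 should then etherify only the allylic primary hydroxyl (the neopentyl primary and hindered secondary hydroxyls being much slower) and comes back to the route at 11.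

**Further compounds**
F1 | step 9 | bicyclic nitronate: ring A fused at C5–C10 to a 1,2-oxazine 2-oxide ring (O–N(O)=C6–C5–C10–C9), C9 bearing the aryloxymethyl and isopropenyl groups | CC(=O)O[C@@H]1CC[C@@]2(C)[C@](COc3ccc4ccc(=O)oc4c3)(C(C)=C)O[N+]([O-])=C[C@@H]2C1(C)C
F2 | step 11 | (3R,5S,10R)-3-acetoxydrima-7,9(11)-dien-6-one | CC(=O)O[C@@H]1CC[C@@]2(C)C(=C)C(C)=CC(=O)[C@@H]2C1(C)C
F3 | step 11 | (3R,5S,9R,10S)-3-acetoxydrim-7-ene-6,11-diol (C6 epimers) | CC(=O)O[C@@H]1CC[C@@]2(C)[C@H](CO)C(C)=CC(O)[C@@H]2C1(C)C
F4 | step 11 | (3R,5S,9R,10S)-3-acetoxy-11-hydroxydrim-7-en-6-one | CC(=O)O[C@@H]1CC[C@@]2(C)[C@H](CO)C(C)=CC(=O)[C@@H]2C1(C)C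
F5 | step 5 | (2Z,6R)-3,7,7-trimethyl-2-(prop-1-en-2-yl)oct-2-ene-1,6,8-triol | OC/C(C(C)=C)=C(/C)CC[C@@H](O)C(C)(C)CO
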